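The cyclohexene ring is numbered C1 (quaternary oxirane carbon), C2 (CHOH), C3 (CHOBz), C4=C5, C6 (oxirane CH). C3 and C6 both carry oxygen and flank the alkene, so the carbocycle is read as an opened furan cycloadduct. Furan-3-ylmethanol supplies C6, C1 with its CH2O branch, C2, C3 and the C3 oxygen. Its Diels–Alder reaction with (Z)-1,2-bis(phenylsulfonyl)ethene (an acetylene equivalent) forms C3–C4 and C5–C6 at once, cis on the oxygen bridge. Rhodium-catalysed anti-SN2' bridge opening, which also resolves the racemate, sets the trans C2/C3 oxygens; desulfonylation reveals C4=C5 and a hydroxyl-directed epoxidation closes the C1–C6 oxirane.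

Key step: step 1

Remark: C1' denotes the exocyclic CH2O carbon; adduct 3 is assumed to be isolable as the exo,exo isomer, and the ligand antipode that consumes the required enantiomer of 3 would be fixed by correlation with 7.

Step 1
Reactants: 1 furan-3-ylmethanol; 2 (Z)-1,2-bis(phenylsulfonyl)ethene
Product: 3 rac-[(1R,4S,5S,6R)-5,6-bis(phenylsulfonyl)-7-oxabicyclo[2.2.1]hept-2-en-2-yl]methanol (exo,exo: both sulfonyl groups cis to each other and syn to the oxygen bridge)
Conditions: CH2Cl2, 25 to 40 °C, dark, 3 d (equilibrating), then crystallisation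
Reagents that add atoms: none
Why: A thermal, concerted, suprafacial [4+2] cycloaddition (Diels–Alder) joins the furan diene (C3=C2–C1=C6) to the doubly sulfonyl-activated cis-alkene, which acts as an acetylene equivalent whose sulfonyl groups leave in step 5; the closest known reactions are the cycloadditions of furan itself with 1,2-bis(phenylsulfonyl)ethenes used to make 7-oxanorbornadienes. The six-membered carbocycle C1–C6 is closed by cycloaddition, both σ-bonds (C3–C4 and C5–C6) forming in the same event, and the furan oxygen becomes the one-atom bridge of the 7-oxabicyclo[2.2.1]heptene. C3 and C6 are necessarily cis because both bonds form on one face of the planar furan, and C4 and C5 keep the cis geometry of the dienophile. The exo orientation of the sulfonyl groups, needed to leave the endo face open in step 2, is expected from thermodynamic control, since furan cycloadditions are reversible and the exo adduct avoids repulsion between the sulfonyl groups and the C1=C2 bridge. No regiochemical question arises because the dienophile is symmetrical. The two faces of the furan are enantiotopic, so 3 should form as a racemate, which the chiral catalyst of step 2 resolves.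

Step 2
Reactants: 3 rac-[(1R,4S,5S,6R)-5,6-bis(phenylsulfonyl)-7-oxabicyclo[2.2.1]hept-2-en-2-yl]methanol
Product: 4 (1S,2R,5R,6S)-3-(hydroxymethyl)-2-(4-methoxyphenoxy)-5,6-bis(phenylsulfonyl)cyclohex-3-en-1-ol
Conditions: [Rh(cod)Cl]2 (2.5 mol%), (R)-1-[(S)-2-(diphenylphosphino)ferrocenyl]ethyldi-tert-butylphosphine (6 mol%), AgOTf then Bu4NI, 4-methoxyphenol (3 equiv), THF, 50 °C, stopped near half conversion
Reagents that add atoms: 4-methoxyphenol, COc1ccc(O)cc1
Why: This is a rhodium-catalysed asymmetric ring opening of an oxabicyclic alkene with a phenol (anti-SN2'), in which the monovalent rhodium catalyst inserts into the bridgehead C6–O bond on the exo face and the phenol attacks C2 from the endo face, setting C2 trans to the retained C3 oxygen; the chiral catalyst should open only the enantiomer whose preferred C–O bond lies next to the unsubstituted alkene carbon (reagent-controlled kinetic resolution, since the other enantiomer would require attack at the substituted C1), and the saturated C4–C5 bridge leaves a single alkene to react.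

Step 3
Reactants: 4 (1S,2R,5R,6S)-3-(hydroxymethyl)-2-(4-methoxyphenoxy)-5,6-bis(phenylsulfonyl)cyclohex-3-en-1-ol
Product: 5 (1S,2R,5R,6S)-3-[(benzoyloxy)methyl]-2-(4-methoxyphenoxy)-5,6-bis(phenylsulfonyl)cyclohex-3-en-1-yl benzoate
Conditions: BzCl (2.6 equiv), pyridine, DMAP (cat.), CH2Cl2, 0 °C to rt
Reagents that add atoms: benzoyl chloride, O=C(Cl)c1ccccc1
Why: DMAP-catalysed acylation should benzoylate both the primary C1'–OH and the secondary C3–OH under weakly basic conditions that do not deprotonate the α-sulfonyl positions, and no stereocentre is touched.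

Step 4
Reactants: 5 (1S,2R,5R,6S)-3-[(benzoyloxy)methyl]-2-(4-methoxyphenoxy)-5,6-bis(phenylsulfonyl)cyclohex-3-en-1-yl benzoate
Product: 6 (1S,2R,5R,6S)-3-[(benzoyloxy)methyl]-2-hydroxy-5,6-bis(phenylsulfonyl)cyclohex-3-en-1-yl benzoate
Conditions: (NH4)2Ce(NO3)6 (2.5 equiv), MeCN/H2O 4:1, 0 °C
Reagents that add atoms: none
Why: In this oxidative dearylation of a 4-methoxyphenyl ether the tetravalent cerium salt oxidises the electron-rich aryl ring and water adds at its ipso carbon, so the C2–O bond stays intact and C2 keeps its configuration, while sulfones, benzoates and the isolated trisubstituted alkene should be inert (no diene is present yet).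

Step 5
Reactants: 6 (1S,2R,5R,6S)-3-[(benzoyloxy)methyl]-2-hydroxy-5,6-bis(phenylsulfonyl)cyclohex-3-en-1-yl benzoate
Product: 7 (1R,6R)-5-[(benzoyloxy)methyl]-6-hydroxycyclohexa-2,4-dien-1-yl benzoate
Conditions: Na/Hg (6% Na), Na2HPO4, MeOH/THF, −20 °C
Reagents that add atoms: none
Why: Reductive elimination of a vicinal bis-sulfone is the standard unmasking of this acetylene equivalent; the allylic C5–S bond should cleave first and the resulting C5 radical or anion expels the C4 sulfinate to give the C4=C5 alkene, with the phosphate buffer suppressing methoxide-induced loss or migration of the benzoates.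

Step 6
Reactants: 7 (1R,6R)-5-[(benzoyloxy)methyl]-6-hydroxycyclohexa-2,4-dien-1-yl benzoate
Product: 8 [(1S,2S,3R,6R)-3-(benzoyloxy)-2-hydroxy-7-oxabicyclo[4.1.0]hept-4-en-1-yl]methyl benzoate
Conditions: mCPBA (1.1 equiv), NaHCO3, CH2Cl2, 0 °C
Reagents that add atoms: 3-chloroperoxybenzoic acid, O=C(OO)c1cccc(Cl)c1
Why: In a hydroxyl-directed peracid epoxidation (Henbest-type) the free C2–OH hydrogen-bonds to the peracid and delivers oxygen to the same face of the adjacent, more electron-rich trisubstituted C1=C6 alkene, which sets C1 and C6 with the oxirane cis to C2–OH and trans to the C3 benzoate, while C4=C5 is deactivated by its allylic benzoate.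

Compound list
1 | furan-3-ylmethanol | OCc1ccoc1 | starting material
2 | (Z)-1,2-bis(phenylsulfonyl)ethene | O=S(=O)(/C=C\S(=O)(=O)c1ccccc1)c1ccccc1 | starting material
3 | rac-[(1R,4S,5S,6R)-5,6-bis(phenylsulfonyl)-7-oxabicyclo[2.2.1]hept-2-en-2-yl]methanol, exo,exo (racemate; the enantiomer drawn is the one consumed in step 2) | OCC1=C[C@@H]2O[C@H]1[C@@H](S(=O)(=O)c3ccccc3)[C@H]2S(=O)(=O)c3ccccc3 | intermediate
4 | (1S,2R,5R,6S)-3-(hydroxymethyl)-2-(4-methoxyphenoxy)-5,6-bis(phenylsulfonyl)cyclohex-3-en-1-ol (OH and aryloxy trans; both sulfonyl groups cis to the OH) | OCC1=C[C@@H](S(=O)(=O)c2ccccc2)[C@@H](S(=O)(=O)c2ccccc2)[C@@H](O)[C@@H]1Oc3ccc(OC)cc3 | intermediate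
5 | (1S,2R,5R,6S)-3-[(benzoyloxy)methyl]-2-(4-methoxyphenoxy)-5,6-bis(phenylsulfonyl)cyclohex-3-en-1-yl benzoate | O=C(OCC1=C[C@@H](S(=O)(=O)c2ccccc2)[C@@H](S(=O)(=O)c2ccccc2)[C@@H](OC(=O)c2ccccc2)[C@@H]1Oc3ccc(OC)cc3)c1ccccc1 | intermediate
6 | (1S,2R,5R,6S)-3-[(benzoyloxy)methyl]-2-hydroxy-5,6-bis(phenylsulfonyl)cyclohex-3-en-1-yl benzoate | O=C(OCC1=C[C@@H](S(=O)(=O)c2ccccc2)[C@@H](S(=O)(=O)c2ccccc2)[C@@H](OC(=O)c2ccccc2)[C@@H]1O)c1ccccc1 | intermediate
7 | (1R,6R)-5-[(benzoyloxy)methyl]-6-hydroxycyclohexa-2,4-dien-1-yl benzoate (trans OH/OBz) | O=C(OCC1=CC=C[C@@H](OC(=O)c2ccccc2)[C@@H]1O)c1ccccc1 | intermediate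
8 | [(1S,2S,3R,6R)-3-(benzoyloxy)-2-hydroxy-7-oxabicyclo[4.1.0]hept-4-en-1-yl]methyl benzoate | O=C(OC[C@@]12O[C@@H]1C=C[C@@H](OC(=O)c1ccccc1)[C@@H]2O)c1ccccc1 | target

Total step count: 6
Longest linear sequence: 6 steps (from 1)

Steps most likely to fail

Step 2. The C–O insertion may be slow on this electron-poor oxabicycle with a trisubstituted alkene, or the catalyst may discriminate the two enantiomers of 3 poorly, so that 4 would be obtained with low enantiomeric purity. The fallback sets out from 3 and comes back at 4. Racemic 3 would be opened completely with an achiral catalyst ([Rh(cod)Cl]2, 1,1'-bis(diphenylphosphino)ferrocene, Bu4NI, 4-methoxyphenol, THF, 60 °C) to give 4 together with its mirror image, (1R,2S,5S,6R)-3-(hydroxymethyl)-2-(4-methoxyphenoxy)-5,6-bis(phenylsulfonyl)cyclohex-3-en-1-ol F1. Both hydroxyl groups would then be esterified with (S)-2-methoxy-2-phenylacetic acid (DCC, DMAP, CH2Cl2) to the diastereomeric bis-esters, the bis[(S)-2-methoxy-2-phenylacetate] of 4 F2 and the bis[(S)-2-methoxy-2-phenylacetate] of the mirror-image diol F3, which would be separated by chromatography or crystallisation. Reductive removal of the auxiliary from F2 (iBu2AlH, CH2Cl2, −78 °C, non-basic so that the α-sulfonyl positions are untouched) should return enantiopure 4.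

Step 5. A carbanion at C4 may expel the neighbouring C3 benzoate instead of the C5 sulfinate (Julia-type elimination), or the benzoyl group may migrate to the free C2–OH under the basic reduction. The fallback sets out from 4 and comes back at 7, and keeps every ester out of the reduction. Dearylation of 4 with (NH4)2Ce(NO3)6 (MeCN/H2O, 0 °C) would give (1S,2R,5R,6S)-3-(hydroxymethyl)-5,6-bis(phenylsulfonyl)cyclohex-3-ene-1,2-diol F4. Sodium amalgam (Na/Hg, Na2HPO4, MeOH/THF, −20 °C) would then act on a substrate whose oxygens are only alkoxides, not leaving groups, to give (1R,2R)-3-(hydroxymethyl)cyclohexa-3,5-diene-1,2-diol F5. Regioselective dibenzoylation (BzCl 2.1 equiv, pyridine, CH2Cl2, −40 °C) should acylate the primary C1'–OH and the less hindered allylic C3–OH before the C2–OH flanked by the substituted C1, giving 7.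

Step 1. The cycloaddition may run under kinetic control and place the sulfonyl groups endo, or the adduct may revert on handling; endo sulfonyl groups would close the face that the nucleophile needs in step 2. The fallback sets out from 1 and comes back at 7; it removes the sulfonyl groups before the bridge is opened, so their orientation no longer matters. Cycloaddition of 1 with (E)-1,2-bis(phenylsulfonyl)ethene (CH2Cl2, rt) would give rac-[5-exo,6-endo-bis(phenylsulfonyl)-7-oxabicyclo[2.2.1]hept-2-en-2-yl]methanol F6, together with its 5-endo,6-exo isomer. Immediate reduction (Na/Hg, Na2HPO4, MeOH/THF) would give rac-(7-oxabicyclo[2.2.1]hepta-2,5-dien-2-yl)methanol F7. The chiral rhodium catalyst of step 2 with 4-methoxybenzyl alcohol would then open the more strained diene anti-SN2' to (1R,6R)-5-(hydroxymethyl)-6-[(4-methoxybenzyl)oxy]cyclohexa-2,4-dien-1-ol F8; the isomers from attack on the unsubstituted C4=C5 alkene would have to be separated. Benzoylation (BzCl, pyridine, DMAP) would give (1R,6R)-5-[(benzoyloxy)methyl]-6-[(4-methoxybenzyl)oxy]cyclohexa-2,4-dien-1-yl benzoate F9, and DDQ (CH2Cl2/pH 7 buffer, 0 °C) would free the C2–OH to give 7.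

Further compounds
F1 | step 2 | (1R,2S,5S,6R)-3-(hydroxymethyl)-2-(4-methoxyphenoxy)-5,6-bis(phenylsulfonyl)cyclohex-3-en-1-ol (mirror image of 4) | OCC1=C[C@H](S(=O)(=O)c2ccccc2)[C@H](S(=O)(=O)c2ccccc2)[C@H](O)[C@H]1Oc3ccc(OC)cc3
F2 | step 2 | bis[(S)-2-methoxy-2-phenylacetate] of 4 | CO[C@H](C(=O)OCC1=C[C@@H](S(=O)(=O)c2ccccc2)[C@@H](S(=O)(=O)c2ccccc2)[C@@H](OC(=O)[C@@H](OC)c2ccccc2)[C@@H]1Oc3ccc(OC)cc3)c1ccccc1
F3 | step 2 | bis[(S)-2-methoxy-2-phenylacetate] of F1 | CO[C@H](C(=O)OCC1=C[C@H](S(=O)(=O)c2ccccc2)[C@H](S(=O)(=O)c2ccccc2)[C@H](OC(=O)[C@@H](OC)c2ccccc2)[C@H]1Oc3ccc(OC)cc3)c1ccccc1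
F4 | step 5 | (1S,2R,5R,6S)-3-(hydroxymethyl)-5,6-bis(phenylsulfonyl)cyclohex-3-ene-1,2-diol | OCC1=C[C@@H](S(=O)(=O)c2ccccc2)[C@@H](S(=O)(=O)c2ccccc2)[C@@H](O)[C@@H]1O
F5 | step 5 | (1R,2R)-3-(hydroxymethyl)cyclohexa-3,5-diene-1,2-diol | OCC1=CC=C[C@@H](O)[C@@H]1O
F6 | step 1 | rac-[5-exo,6-endo-bis(phenylsulfonyl)-7-oxabicyclo[2.2.1]hept-2-en-2-yl]methanol (trans; one enantiomer of one of the two trans diastereomers drawn) | OCC1=C[C@@H]2O[C@H]1[C@H](S(=O)(=O)c3ccccc3)[C@H]2S(=O)(=O)c3ccccc3
F7 | step 1 | rac-(7-oxabicyclo[2.2.1]hepta-2,5-dien-2-yl)methanol (the enantiomer drawn leads to 7) | OCC1=C[C@@H]2O[C@H]1C=C2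
F8 | step 1 | (1R,6R)-5-(hydroxymethyl)-6-[(4-methoxybenzyl)oxy]cyclohexa-2,4-dien-1-ol | OCC1=CC=C[C@@H](O)[C@@H]1OCc2ccc(OC)cc2
F9 | step 1 | (1R,6R)-5-[(benzoyloxy)methyl]-6-[(4-methoxybenzyl)oxy]cyclohexa-2,4-dien-1-yl benzoate | O=C(OCC1=CC=C[C@@H](OC(=O)c2ccccc2)[C@@H]1OCc2ccc(OC)cc2)c1ccccc1
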